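**Plan** (labdane numbering of the target is used for every intermediate)

1. Retrosynthesis: the C7 hydroxyl (allylic oxidation at the C8=C17 methylene) and the two esters go first. Ring A and ring B are then opened together at C3–C4 and C5–C10 to an acyclic epoxy aldehyde, which is cut at C9–C10 (allylboration) and C8–C9 (alkenyllithium addition).
2. Forward: (R)-linalool (C9, C11–C16), 6-methylhept-5-en-2-one (C4–C8, C17–C19) and (R)-α-hydroxy-γ-butyrolactone (C10, C1–C3) are joined through a borylated (E)-nerolidol-type chain; a sulfur ylide adds C20.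
3. Rings: Cp2TiCl opens the C10–C20 oxirane; the C10 radical closes ring B on C5 of the C4=C5 isopropylidene group, and the resulting C4 radical closes ring A on the C3 aldehyde.
4. Enabling feature: the oxirane carbon C10 carries both the C9–C8–C7–C6 chain to the C4=C5 alkene and the C1–C2 chain to the C3 aldehyde, so C5 and then C3 lie in 6-exo reach. The two oxygens end as the C20 and C3 hydroxyls and the isopropylidene carbon as the gem-dimethyl C4.
5. Stereochemistry: C13 from linalool, C2 from the lactone, C9 from catalyst-controlled allylboration; C10, C5 and C3 from the chair–chair cascade; C7 from the ene/[2,3] course of the SeO2 oxidation.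

Key step: step 14

Assumption: the carbinol carbon of 7 and 8 and the oxirane carbon C10 of 17 and 18 form as epimer mixtures, which is harmless because both centres become trigonal later.

**Route**

Step 1
Reactants: 1 (R)-linalool
Product: 2 (R)-linalool triethylsilyl ether
Conditions: TESOTf, 2,6-lutidine, CH2Cl2, −78 to 0 °C
Reagents that add atoms: triethylsilyl trifluoromethanesulfonate, CC[Si](CC)(CC)OS(=O)(=O)C(F)(F)F
Why: Silylation of the tertiary allylic alcohol with a silyl triflate and a hindered pyridine base is a standard protection and leaves C13 untouched.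

Step 2
Reactants: 2 (R)-linalool triethylsilyl ether
Product: 3 (4R)-4-methyl-4-(triethylsilyloxy)hex-5-enal
Conditions: O3 (1 equiv), CH2Cl2, pyridine, −78 °C; then Me2S
Reagents that add atoms: ozone, [O-][O+]=O
Why: Ozonolysis is chemoselective for the electron-rich trisubstituted alkene over the vinyl group next to the silyloxy-bearing quaternary carbon, and reductive work-up gives the aldehyde without touching C13.

Step 3
Reactants: 4 6-methylhept-5-en-2-one
Product: 5 6-methylhept-5-en-2-one 2,4,6-triisopropylbenzenesulfonylhydrazone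
Conditions: 2,4,6-triisopropylbenzenesulfonyl hydrazide, MeOH, cat. HCl, rt
Reagents that add atoms: 2,4,6-triisopropylbenzenesulfonohydrazide, CC(C)c1cc(C(C)C)c(S(=O)(=O)NN)c(C(C)C)c1
Why: Acid-catalysed condensation of the methyl ketone with the arenesulfonyl hydrazide gives the hydrazone needed for the Shapiro reaction.

Step 4
Reactants: 5 sulfonylhydrazone of 6-methylhept-5-en-2-one; 3 (4R)-4-methyl-4-(triethylsilyloxy)hex-5-enal
Product: 8 methyl (3R)-3,11-dimethyl-7-methylidene-3-(triethylsilyloxy)dodeca-1,10-dien-6-yl carbonate (C6 epimers), via alkenyllithium 6 (not isolated), via lithium alkoxide 7 (not isolated)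
Conditions: 5, n-BuLi (2.2 equiv), THF, −78 to 0 °C; then 3, −78 °C; then ClCO2Me, −78 to 0 °C
Reagents that add atoms: methyl chloroformate, COC(=O)Cl
Why: Shapiro reaction: deprotonation at N–H and then at the methyl group, with loss of sulfinate and N2, gives the less substituted alkenyllithium, which adds 1,2 to aldehyde 3 before the alkoxide is acylated in the same flask; the carbinol carbon forms as an epimer mixture that is removed in step 5.

Step 5
Reactants: 8 allylic methyl carbonate
Product: 9 triethyl{[(3R,5E)-3,11-dimethyl-7-methylidenedodeca-1,5,10-trien-3-yl]oxy}silane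
Conditions: Pd(PPh3)4 (5 mol %), Et3N, 1,4-dioxane, 90 °C
Reagents that add atoms: none
Why: Tsuji–Trost-type elimination: zerovalent palladium ionises the allylic carbonate to a π-allyl complex, and β-hydride loss from C11, the only position that can give a conjugated diene, gives the (E)-1,3-diene.

Step 6
Reactants: 9 (5E)-1,3-diene
Product: 10 triethyl{[(3R,6E)-3,11-dimethyl-7-[(4,4,5,5-tetramethyl-1,3,2-dioxaborolan-2-yl)methyl]dodeca-1,6,10-trien-3-yl]oxy}silane (CH2B cis to C11 of the labdane numbering)
Conditions: Ni(cod)2 (5 mol %), PCy3 (5 mol %), pinacolborane, toluene, rt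
Reagents that add atoms: pinacolborane, B1OC(C)(C)C(C)(C)O1
Why: Nickel-catalysed 1,4-hydroboration of the 1,3-diene places boron on the terminal CH2 (C17) and hydrogen on C11 through an s-cis π-allyl intermediate, which sets the boron-bearing CH2 cis to C11 and leaves the isolated alkenes untouched.

Step 7
Reactants: 11 (R)-α-hydroxy-γ-butyrolactone
Product: 12 (3R)-3-(tert-butyldimethylsilyloxy)oxolan-2-one
Conditions: TBSCl, imidazole, DMF, rt
Reagents that add atoms: tert-butyldimethylsilyl chloride, CC(C)(C)[Si](C)(C)Cl
Why: Standard silylation of the secondary alcohol; C2 is untouched.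

Step 8
Reactants: 12 silylated lactone
Product: 13 (2R)-2-(tert-butyldimethylsilyloxy)-4-hydroxy-N-methoxy-N-methylbutanamide
Conditions: MeNHOMe·HCl, AlMe3, CH2Cl2, 0 °C to rt
Reagents that add atoms: N,O-dimethylhydroxylamine hydrochloride, CNOC.Cl
Why: Weinreb aminolysis of the lactone with the aluminium amide opens the ring and frees the primary alcohol without touching C2.

Step 9
Reactants: 13 hydroxy Weinreb amide
Product: 14 (2R)-2-(tert-butyldimethylsilyloxy)-N-methoxy-N-methyl-4-oxobutanamide
Conditions: Dess–Martin periodinane, pyridine, CH2Cl2, 0 °C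
Reagents that add atoms: none
Why: Dess–Martin oxidation gives the aldehyde under non-basic conditions, which avoids β-elimination of the silyloxy group.

Step 10
Reactants: 10 allylboronate; 14 aldehyde
Product: 15 (2R,9S,10S,13R)-homoallylic alcohol (hydroxyl at C10, C9 bearing the C8=C17 methylene unit and the C11–C16 chain, silyl ether at C2, Weinreb amide at C3)
Conditions: (R)-TRIP [(R)-3,3'-bis(2,4,6-triisopropylphenyl)-1,1'-binaphthyl-2,2'-diyl hydrogen phosphate] (5 mol %), 4 Å MS, toluene, −30 °C
Reagents that add atoms: none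
Why: Chiral phosphoric acid-catalysed allylboration through a closed chair transition state: the γ-substituent cis to the CH2B group sits axial and gives the syn adduct, and (R)-TRIP is expected to direct the allyl unit to the Re face of the aldehyde, which together set C9 as (S) with the C8=C17 methylene in place (the C10 carbinol centre is removed in step 11).

Step 11
Reactants: 15 homoallylic alcohol
Product: 16 (2R,9S,13R)-C10 ketone
Conditions: Dess–Martin periodinane, pyridine, CH2Cl2, 0 °C
Reagents that add atoms: none
Why: Buffered Dess–Martin oxidation gives the β,γ-unsaturated ketone without epimerising the doubly activated C9–H.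

Step 12
Reactants: 16 C10 ketone
Product: 17 (2R,9S,13R)-C10–C20 oxirane (C10 epimers) with the Weinreb amide at C3
Conditions: Me3S+ I−, n-BuLi, THF, −10 °C; then 16, −78 to 0 °C
Reagents that add atoms: trimethylsulfonium iodide, C[S+](C)C.[I-]
Why: Corey–Chaykovsky reaction: dimethylsulfonium methylide adds to the ketone at low temperature faster than it deprotonates it and the betaine closes to the 2,2-disubstituted oxirane, while the Weinreb amide is inert; the oxirane carbon forms as an epimer mixture that converges in step 14.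

Step 13
Reactants: 17 epoxy Weinreb amide
Product: 18 (2R,9S,13R)-epoxy aldehyde (C3 aldehyde, C2 silyl ether, C10–C20 oxirane, C4=C5 isopropylidene)
Conditions: i-Bu2AlH, THF, −78 °C; then aq KNaC4H4O6
Reagents that add atoms: none
Why: Reduction of the Weinreb amide stops at the chelated tetrahedral intermediate at −78 °C and gives the α-silyloxy aldehyde on work-up, with the oxirane untouched at this temperature.

Step 14
Reactants: 18 epoxy aldehyde
Product: 19 (13R)-2α-(tert-butyldimethylsilyloxy)-13-(triethylsilyloxy)labda-8(17),14-diene-3α,20-diol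
Conditions: Cp2TiCl2 (2.5 equiv), Mn (8 equiv), THF, rt, slow addition of 18; then dilute aq HCl, 0 °C
Reagents that add atoms: none
Why: Proposed new method: Cp2TiCl (trivalent titanium) opens the 2,2-disubstituted oxirane by single-electron transfer to the tertiary β-titanoxy C10 radical, which adds 6-exo-trig to C5 of the isopropylidene group (ring B, C5–C10 bond); the tertiary C4 radical then adds 6-exo-trig to the titanium-bound aldehyde carbon C3 (ring A, C3–C4 bond), and a second Cp2TiCl reduces the alkoxy radical at once, which makes the otherwise reversible carbonyl addition productive. The closest known reaction types are the Cp2TiCl-mediated epoxypolyene radical cyclization and the Cp2TiCl-mediated addition of epoxide-derived radicals to aldehydes, which have not been shown coupled in one cascade on this substrate class. Ring B should close through a chair with the C9 side chain, the developing C4 centre and the β-branched C1 arm equatorial and the CH2OTi arm axial, so that C9 controls C5 and C10 and a trans-decalin results. Ring A should close through a chair with the C2 silyloxy group equatorial, and C2 controls C3 because the Felkin–Anh arrangement (C2–O bond anti to the incoming C4, carbonyl oxygen gauche to C1) places the new hydroxyl axial and cis to the C2 oxygen. The step needs the C10 radical to choose the isopropylidene group over the remote vinyl group (7-endo) and the aldehyde (4-exo), which the faster 6-exo addition that forms a tertiary radical should secure, and it needs both oxirane epimers to converge, which the planar radical secures.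

Step 15
Reactants: 19 decalin diol
Product: 20 (13R)-20-acetoxy-2α-(tert-butyldimethylsilyloxy)-13-(triethylsilyloxy)labda-8(17),14-dien-3α-ol
Conditions: Ac2O (1.1 equiv), pyridine, CH2Cl2, 0 °C
Reagents that add atoms: acetic anhydride, CC(=O)OC(C)=O
Why: Acetylation is selective for the primary C20 hydroxyl because the C3 hydroxyl is axial and flanked by the gem-dimethyl group and the silyloxy group.

Step 16
Reactants: 20 monoacetate
Product: 21 (13R)-20-acetoxylabda-8(17),14-diene-2α,3α,13-triol
Conditions: HF·pyridine, THF/pyridine, 0 °C to rt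
Reagents that add atoms: none
Why: Buffered fluoride cleavage removes both silyl ethers and leaves the acetate and the tertiary allylic alcohol intact.

Step 17
Reactants: 21 triol
Product: 22 (13R)-20-acetoxy-2α-angeloyloxylabda-8(17),14-diene-3α,13-diol
Conditions: angelic acid, 2,4,6-trichlorobenzoyl chloride, Et3N, toluene, rt; then 21, 75 °C
Reagents that add atoms: angelic acid, C/C=C(/C)C(=O)O
Why: Yamaguchi esterification without DMAP transfers the angeloyl group with its (Z)-geometry intact, and the equatorial C2 hydroxyl reacts in preference to the axial neopentyl C3 hydroxyl and the tertiary C13 hydroxyl.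

Step 18
Reactants: 22 angelate
Product: 23 (13R)-20-acetoxy-2α-angeloyloxylabda-8(17),14-diene-3α,7α,13-triol (target)
Conditions: SeO2 (0.5 equiv), t-BuOOH (2 equiv), CH2Cl2, 0 °C to rt
Reagents that add atoms: selenium dioxide, O=[Se]=O; tert-butyl hydroperoxide, CC(C)(C)OO
Why: Riley allylic oxidation: the ene reaction of SeO2 at the 1,1-disubstituted C8=C17 alkene with the axial 7α-hydrogen and the following [2,3]-sigmatropic shift return the exocyclic alkene and deliver the hydroxyl axially (7α), while the electron-poor angelate alkene and the vinyl group, which has no allylic hydrogen, are left alone.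

**Compound list**

1 | (R)-linalool | C=C[C@](C)(O)CCC=C(C)C | starting material
2 | (R)-linalool triethylsilyl ether | C=C[C@](C)(O[Si](CC)(CC)CC)CCC=C(C)C | intermediate
3 | (4R)-4-methyl-4-(triethylsilyloxy)hex-5-enal | C=C[C@](C)(O[Si](CC)(CC)CC)CCC=O | intermediate
4 | 6-methylhept-5-en-2-one | CC(=O)CCC=C(C)C | starting material
5 | 6-methylhept-5-en-2-one 2,4,6-triisopropylbenzenesulfonylhydrazone | CC(CCC=C(C)C)=NNS(=O)(=O)c1c(C(C)C)cc(C(C)C)cc1C(C)C | intermediate
6 | (6-methylhepta-1,5-dien-2-yl)lithium | [Li]C(=C)CCC=C(C)C | intermediate (not isolated)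
7 | lithium (3R)-3,11-dimethyl-7-methylidene-3-(triethylsilyloxy)dodeca-1,10-dien-6-olate (C6 epimers) | C=C[C@](C)(O[Si](CC)(CC)CC)CCC([O-])C(=C)CCC=C(C)C.[Li+] | intermediate (not isolated)
8 | methyl (3R)-3,11-dimethyl-7-methylidene-3-(triethylsilyloxy)dodeca-1,10-dien-6-yl carbonate (C6 epimers) | C=C[C@](C)(O[Si](CC)(CC)CC)CCC(OC(=O)OC)C(=C)CCC=C(C)C | intermediate
9 | triethyl{[(3R,5E)-3,11-dimethyl-7-methylidenedodeca-1,5,10-trien-3-yl]oxy}silane | C=C[C@](C)(O[Si](CC)(CC)CC)C/C=C/C(=C)CCC=C(C)C | intermediate
10 | (3R,6E)-nerolidol triethylsilyl ether borylated (pinacol boronate) at the C7 methyl group | C=C[C@](C)(O[Si](CC)(CC)CC)CC/C=C(\CB1OC(C)(C)C(C)(C)O1)CCC=C(C)C | intermediate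
11 | (R)-α-hydroxy-γ-butyrolactone | O=C1[C@H](O)CCO1 | starting material
12 | (3R)-3-(tert-butyldimethylsilyloxy)oxolan-2-one | O=C1[C@H](O[Si](C)(C)C(C)(C)C)CCO1 | intermediate
13 | (2R)-2-(tert-butyldimethylsilyloxy)-4-hydroxy-N-methoxy-N-methylbutanamide | CON(C)C(=O)[C@H](O[Si](C)(C)C(C)(C)C)CCO | intermediate
14 | (2R)-2-(tert-butyldimethylsilyloxy)-N-methoxy-N-methyl-4-oxobutanamide | CON(C)C(=O)[C@H](O[Si](C)(C)C(C)(C)C)CC=O | intermediate
15 | (2R,9S,10S,13R)-homoallylic alcohol (C10 hydroxyl, C2 silyl ether, C3 Weinreb amide) | C=C[C@](C)(O[Si](CC)(CC)CC)CC[C@H]([C@@H](O)C[C@@H](O[Si](C)(C)C(C)(C)C)C(=O)N(C)OC)C(=C)CCC=C(C)C | intermediate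
16 | (2R,9S,13R)-C10 ketone | C=C[C@](C)(O[Si](CC)(CC)CC)CC[C@H](C(=O)C[C@@H](O[Si](C)(C)C(C)(C)C)C(=O)N(C)OC)C(=C)CCC=C(C)C | intermediate
17 | (2R,9S,13R)-C10–C20 oxirane with C3 Weinreb amide (C10 epimers) | C=C[C@](C)(O[Si](CC)(CC)CC)CC[C@H](C1(CO1)C[C@@H](O[Si](C)(C)C(C)(C)C)C(=O)N(C)OC)C(=C)CCC=C(C)C | intermediate
18 | (2R,9S,13R)-epoxy aldehyde (C10 epimers) | C=C[C@](C)(O[Si](CC)(CC)CC)CC[C@H](C1(CO1)C[C@@H](O[Si](C)(C)C(C)(C)C)C=O)C(=C)CCC=C(C)C | intermediate
19 | (13R)-2α-(tert-butyldimethylsilyloxy)-13-(triethylsilyloxy)labda-8(17),14-diene-3α,20-diol | C=C[C@](C)(O[Si](CC)(CC)CC)CC[C@H]1C(=C)CC[C@H]2C(C)(C)[C@H](O)[C@H](O[Si](C)(C)C(C)(C)C)C[C@]12CO | intermediate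
20 | (13R)-20-acetoxy-2α-(tert-butyldimethylsilyloxy)-13-(triethylsilyloxy)labda-8(17),14-dien-3α-ol | C=C[C@](C)(O[Si](CC)(CC)CC)CC[C@H]1C(=C)CC[C@H]2C(C)(C)[C@H](O)[C@H](O[Si](C)(C)C(C)(C)C)C[C@]12COC(C)=O | intermediate
21 | (13R)-20-acetoxylabda-8(17),14-diene-2α,3α,13-triol | C=C[C@](C)(O)CC[C@H]1C(=C)CC[C@H]2C(C)(C)[C@H](O)[C@H](O)C[C@]12COC(C)=O | intermediate
22 | (13R)-20-acetoxy-2α-angeloyloxylabda-8(17),14-diene-3α,13-diol | C=C[C@](C)(O)CC[C@H]1C(=C)CC[C@H]2C(C)(C)[C@H](O)[C@H](OC(=O)/C(C)=C\C)C[C@]12COC(C)=O | intermediate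
23 | (13R)-20-acetoxy-2α-angeloyloxylabda-8(17),14-diene-3α,7α,13-triol | C=C[C@](C)(O)CC[C@H]1C(=C)[C@H](O)C[C@H]2C(C)(C)[C@H](O)[C@H](OC(=O)/C(C)=C\C)C[C@]12COC(C)=O | target

**Count and risks**

Total steps: 18. Longest linear sequence: 14 (steps 1, 2, 4, 5, 6 and 10 to 18, from (R)-linalool).

Steps most likely to fail:

1. Step 14 (proposed new method). The C10 radical may add 4-exo to the aldehyde or 7-endo to the vinyl group, the C4 radical may be lost by hydrogen abstraction before it reaches the carbonyl, or facial selectivity at C10 may be poor.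
 Fallback: the rings are closed one after the other with known radical reactions, setting out from epoxy Weinreb amide 17. Cp2TiCl (Cp2TiCl2, Mn, THF) effects the known epoxide opening and 6-exo-trig closure of ring B with the C4 radical ending as an isopropenyl group, giving the monocyclic 3,4-seco alcohol F1, at which stage C10 epimers can be separated. TESCl/imidazole gives the 20-O-triethylsilyl ether F2, and i-Bu2AlH at −78 °C gives the aldehyde F3. Fe(acac)3/PhSiH3 in EtOH then regenerates the C4 radical by Markovnikov hydrogen-atom transfer to the isopropenyl group and closes ring A on the aldehyde (known hydrogen-atom-transfer-initiated alkene–carbonyl cyclization) to give the 20-O-triethylsilyl decalin F4; the C8 methylene is the competing hydrogen-atom acceptor. PPTS/MeOH removes the primary silyl ether and the route is rejoined at diol 19.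

2. Step 10. Facial control at the aldehyde by the catalyst may be insufficient with the trisubstituted boronate and the chiral aldehyde, which would give the wrong C9 configuration, or addition may be slow.
 Fallback: stoichiometric reagent control, setting out from boronate 10. KHF2 in MeOH/H2O gives the potassium trifluoroborate F5; TMSCl and diisopropyl (S,S)-tartrate give the tartrate-modified allylboronate F6, which is expected to add to the Re face of 14 (toluene, 4 Å MS, −78 °C) through the same chair and rejoins the route at alcohol 15.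

3. Step 18. Over-oxidation to the enone, attack at the C9–H or at the angelate methyl groups, or poor facial selectivity may occur.
 Fallback: the oxidation is taken apart into known steps, setting out from 22. Ene-type allylic chlorination (NCS, cat. PhSeCl, CH2Cl2) gives the rearranged 17-chloro-7-ene F7; PhSeNa (PhSeSePh, NaBH4, EtOH) gives the allylic phenyl selenide F8; H2O2/pyridine forms the selenoxide, whose [2,3]-sigmatropic shift delivers the oxygen to C7, restores the 8(17)-alkene and rejoins the route at 23.

Further compounds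

F1 | step 14 | (2R,13R)-2-(tert-butyldimethylsilyloxy)-20-hydroxy-13-(triethylsilyloxy)-3,4-seco-labda-4(18),8(17),14-trien-3-oic acid N-methoxy-N-methylamide | C=C[C@](C)(O[Si](CC)(CC)CC)CC[C@H]1C(=C)CC[C@@H](C(C)=C)[C@]1(CO)C[C@@H](O[Si](C)(C)C(C)(C)C)C(=O)N(C)OC
F2 | step 14 | 20-O-triethylsilyl ether of F1 | C=C[C@](C)(O[Si](CC)(CC)CC)CC[C@H]1C(=C)CC[C@@H](C(C)=C)[C@]1(CO[Si](CC)(CC)CC)C[C@@H](O[Si](C)(C)C(C)(C)C)C(=O)N(C)OC
F3 | step 14 | (2R,13R)-2-(tert-butyldimethylsilyloxy)-13,20-bis(triethylsilyloxy)-3,4-seco-labda-4(18),8(17),14-trien-3-al | C=C[C@](C)(O[Si](CC)(CC)CC)CC[C@H]1C(=C)CC[C@@H](C(C)=C)[C@]1(CO[Si](CC)(CC)CC)C[C@@H](O[Si](C)(C)C(C)(C)C)C=O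
F4 | step 14 | (13R)-2α-(tert-butyldimethylsilyloxy)-13,20-bis(triethylsilyloxy)labda-8(17),14-dien-3α-ol | C=C[C@](C)(O[Si](CC)(CC)CC)CC[C@H]1C(=C)CC[C@H]2C(C)(C)[C@H](O)[C@H](O[Si](C)(C)C(C)(C)C)C[C@]12CO[Si](CC)(CC)CC
F5 | step 10 | potassium trifluoroborate corresponding to boronate 10 | C=C[C@](C)(O[Si](CC)(CC)CC)CC/C=C(\C[B-](F)(F)F)CCC=C(C)C.[K+]
F6 | step 10 | diisopropyl (S,S)-tartrate boronate corresponding to 10 | C=C[C@](C)(O[Si](CC)(CC)CC)CC/C=C(\CB1O[C@H](C(=O)OC(C)C)[C@@H](C(=O)OC(C)C)O1)CCC=C(C)C
F7 | step 18 | (13R)-20-acetoxy-2α-angeloyloxy-17-chlorolabda-7,14-diene-3α,13-diol | C=C[C@](C)(O)CC[C@H]1C(CCl)=CC[C@H]2C(C)(C)[C@H](O)[C@H](OC(=O)/C(C)=C\C)C[C@]12COC(C)=O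
F8 | step 18 | (13R)-20-acetoxy-2α-angeloyloxy-17-(phenylselanyl)labda-7,14-diene-3α,13-diol | C=C[C@](C)(O)CC[C@H]1C(C[Se]c3ccccc3)=CC[C@H]2C(C)(C)[C@H](O)[C@H](OC(=O)/C(C)=C\C)C[C@]12COC(C)=O
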